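The earlier runs and the new flask are calculated for an exercise, noise included.

One number carried my reckoning for the gamma flask: the loss number, the share of the charge lost from target by the moment the solid substrate is spent.

- gamma: solid substrate 0.25 M; target 2.5 mM; the very flask that is asked about, followed so far
- flask: solid substrate 0.25 M; target 2.50 mM; time 6.0 d

gamma run (percent of the solid substrate charged)

| time / h | target / % | solid substrate / % |
|---|---|---|
| 10.0 | 25.8 | 74.3 |
| 12.0 | 31.0 | 69.8 |
| 15.0 | 38.5 | 60.9 |
| 20.0 | 49.9 | 47.8 |
| 25.0 | 62.4 | 35.3 |
| 30.0 | 73.7 | 22.3 |
| 40.0 | 91.5 | 0 |

(each reading ± 0.5 percentage points)

- solid substrate is a solid; its amount is given per volume of the solution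
- at the start none of the solid substrate is in solution

- when, up to 6.0 d, the flask holds most target
- the amount of target, in percent of the solid substrate charged, at that time

The solid fell on a straight line, a zero-order feed, at 0.0260 h⁻¹ of the charge, so it reached zero at

t = 1.61 d.

At 30.0 h the balance, counting the charged target, came short by 5.00%. Spread over the average target up to then, this gave a first-order loss of

k = 0.00446 h⁻¹.

Target rose almost linearly, so I took its average over the feed as the mean of its charged amount and its end value, and set

h = k·t/2 = 8.61%.

The end value then had to equal the charge plus charged target, minus h times the sum of charged target and end value, which solved to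

92.9%.

The charge plus charged target, less this end value, came to 8.08%, the loss number. The feed outran the loss at that end value, so I put the peak at t.

Was one number enough? Decay from that peak gave 92.3% at 40.0 h, against the unused reading of 91.5%, a gap of 0.80 percentage points, larger than the scatter of 0.5 points.

The forecast said 92% at 1.62 d, lower than my end value and later than my time; its ground for the peak was that “conversion stops almost as soon as the solid is gone”.

The flask gave 92.4% at 1.60 d.

    starting material → target (k = 3.34 × 10⁻⁴ h⁻¹)
    target → over-reaction product (k = 0.00468 h⁻¹)
    starting material + target → 2 target (k = 582 M⁻¹ h⁻¹)
    solid substrate ⇌ starting material, rate k4*(cs4 - [starting material]) while solid is left; crystals form when [starting material] > cs4 (solubility = 34.0 mM, k = 0.193 h⁻¹)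

At that time it held 8.59% of over-reaction product, beside my loss number of 8.08%. For the neighbour flask charged with 0.62 M of solid substrate, I held the molar feed and k as before, so h grew with the charge to 21.3%. That put its peak at 82.7% and its loss number at 17.7%, and the neighbour's highest amount of target is 81.1%.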